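**Retrosynthetic overview**
- Late Negishi sp3–sp2 coupling joins a C16 cyclohexane iodide (the core) to a C14 alkenyl iodide (the side chain); desilylation, primary-selective oxidation to the enal, acetylation and a last desilylation follow.
- Core: stereochemistry is relayed from one CBS-set carbinol through anti cuprate addition, trans enolate allylation and axial MeLi addition.
- Z-tetrasubstituted enal precursor: kinetic enol triflate, Suzuki coupling with a 2-borylallyl ether, then Cr(CO)3-catalysed 1,4-hydrogenation of the s-cis diene.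
- Side chain: two Zr-catalysed carboaluminations give the E-trisubstituted alkenes; the carbinol comes from (S)-glycidol by Cu-catalysed epoxide opening and Ohira–Bestmann homologation.
- Rings: the single cyclohexane is never formed in the route; it is carried from 3-methylcyclohex-2-en-1-one.

Assumption: small commercial carbon sources used as reagents (allyl iodide, MeLi, AlMe3, lithium acetylide, the Ohira–Bestmann reagent, Ac2O) appear under "Reagents that add atoms" and are not numbered.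

Abbreviations: TBS = tert-butyldimethylsilyl, TBDPS = tert-butyldiphenylsilyl, TES = triethylsilyl, TMS = trimethylsilyl, PMB = 4-methoxybenzyl, Tf = trifluoromethanesulfonyl, pin = pinacolato, DMP = Dess–Martin periodinane.

**Core fragment**

Step 1
Reactants: 1 3-methylcyclohex-2-en-1-one
Product: 2 (S)-3-methylcyclohex-2-en-1-ol
Conditions: (R)-2-methyl-CBS-oxazaborolidine (10 mol %), BH3·SMe2, THF, −20 °C
Reagents that add atoms: none
Why: CBS reduction, in which the (R)-oxazaborolidine differentiates the alkenyl (large) and CH2 (small) flanks and delivers hydride to the face that gives the (S)-allylic alcohol.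

Step 2
Reactants: 2 (S)-3-methylcyclohex-2-en-1-ol
Product: 3 (S)-3-methylcyclohex-2-en-1-yl TBS ether
Conditions: TBSCl, imidazole, DMF, rt
Reagents that add atoms: tert-butyldimethylsilyl chloride (CC(C)(C)[Si](C)(C)Cl)
Why: Standard silylation of a secondary alcohol that leaves the stereocentre untouched.

Step 3
Reactants: 3 (S)-3-methylcyclohex-2-en-1-yl TBS ether
Product: 4 (4S)-4-(TBSO)-2-methylcyclohex-2-en-1-ol (both C1 epimers)
Conditions: SeO2 (0.2 equiv), t-BuOOH (3 equiv), CH2Cl2, 0 °C → rt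
Reagents that add atoms: selenium dioxide (O=[Se]=O), tert-butyl hydroperoxide (CC(C)(C)OO)
Why: SeO2 allylic oxidation (ene reaction then [2,3]-shift) hydroxylates the ring CH2 on the more substituted alkene terminus and not the silyloxy-bearing CH, and the new carbinol epimers converge in step 4.

Step 4
Reactants: 4 (4S)-4-(TBSO)-2-methylcyclohex-2-en-1-ol
Product: 5 (S)-4-(TBSO)-2-methylcyclohex-2-en-1-one
Conditions: DMP, CH2Cl2, rt
Reagents that add atoms: none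
Why: Dess–Martin oxidation of the allylic alcohol to the enone under neutral conditions that do not touch the silyloxy stereocentre.

Step 5
Reactants: 6 3-bromopropan-1-ol
Product: 7 (3-bromopropoxy)(tert-butyl)diphenylsilane
Conditions: TBDPSCl, imidazole, CH2Cl2, 0 °C → rt
Reagents that add atoms: tert-butyldiphenylsilyl chloride (CC(C)(C)[Si](Cl)(c1ccccc1)c1ccccc1)
Why: Silylation of the primary alcohol so that the bromide can be turned into a Grignard reagent.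

Step 6
Reactants: 5 (S)-4-(TBSO)-2-methylcyclohex-2-en-1-one; 7 (3-bromopropoxy)(tert-butyl)diphenylsilane
Product: 9 (1S,2S)-1-(TBSO)-2-[3-(TBDPSO)propyl]-3-methyl-4-(TMSO)cyclohex-3-ene, via Grignard reagent 8 (not isolated)
Conditions: 7, Mg, THF, rt → 40 °C; then 5, CuBr·SMe2 (10 mol %), TMSCl, HMPA, THF, −78 °C
Reagents that add atoms: chlorotrimethylsilane (C[Si](C)(C)Cl)
Why: Copper-catalysed 1,4-addition of the Grignard reagent with silyl trapping, in which the nucleophile enters anti to the adjacent silyloxy group (new side chain trans to OTBS) and the enolate is stored regiospecifically.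

Step 7
Reactants: 9 (1S,2S)-1-(TBSO)-2-[3-(TBDPSO)propyl]-3-methyl-4-(TMSO)cyclohex-3-ene
Product: 11 (2S,3S,4S)-2-allyl-4-(TBSO)-3-[3-(TBDPSO)propyl]-2-methylcyclohexan-1-one, via lithium enolate 10 (not isolated)
Conditions: MeLi, THF, 0 °C; then allyl iodide, HMPA, −78 → 0 °C
Reagents that add atoms: allyl iodide (C=CCI)
Why: Regiospecific enolate alkylation after MeLi cleavage of the silyl enol ether, with allyl iodide approaching anti to the neighbouring side chain so the quaternary carbon carries allyl trans to it.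

Step 8
Reactants: 11 (2S,3S,4S)-2-allyl-4-(TBSO)-3-[3-(TBDPSO)propyl]-2-methylcyclohexan-1-one
Product: 12 (1S,2S,3S,4S)-2-allyl-4-(TBSO)-3-[3-(TBDPSO)propyl]-1,2-dimethylcyclohexan-1-ol
Conditions: MeLi, CeCl3, THF, −78 °C
Reagents that add atoms: methyllithium ([Li]C)
Why: Organocerium 1,2-addition to the chair in which OTBS and the side chain are equatorial and the α-methyl is axial, so methyl attacks the opposite (axial) face and ends trans to the α-methyl.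

Step 9
Reactants: 12 (1S,2S,3S,4S)-2-allyl-4-(TBSO)-3-[3-(TBDPSO)propyl]-1,2-dimethylcyclohexan-1-ol
Product: 13 (1S,2S,3S,4S)-2-allyl-3-[3-(TBDPSO)propyl]-1,2-dimethylcyclohexane-1,4-diol
Conditions: camphorsulfonic acid (0.2 equiv), MeOH/CH2Cl2, rt
Reagents that add atoms: none
Why: Acid methanolysis removes the secondary TBS ether while the far more acid-stable primary TBDPS ether stays.

Step 10
Reactants: 13 (1S,2S,3S,4S)-2-allyl-3-[3-(TBDPSO)propyl]-1,2-dimethylcyclohexane-1,4-diol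
Product: 14 (2S,3S,4S)-3-allyl-2-[3-(TBDPSO)propyl]-4-hydroxy-3,4-dimethylcyclohexan-1-one
Conditions: DMP, CH2Cl2, rt
Reagents that add atoms: none
Why: Dess–Martin oxidation can only touch the secondary alcohol, and its neutral conditions keep the α-stereocentre.

Step 11
Reactants: 14 (2S,3S,4S)-3-allyl-2-[3-(TBDPSO)propyl]-4-hydroxy-3,4-dimethylcyclohexan-1-one
Product: 15 (2S,3S,4S)-3-allyl-2-[3-(TBDPSO)propyl]-3,4-dimethyl-4-(TESO)cyclohexan-1-one
Conditions: TESOTf, 2,6-lutidine, CH2Cl2, −78 → 0 °C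
Reagents that add atoms: triethylsilyl trifluoromethanesulfonate (CC[Si](CC)(CC)OS(=O)(=O)C(F)(F)F)
Why: Silyl triflate protection of the hindered tertiary alcohol, needed before the strong base and organozinc steps.

Step 12
Reactants: 15 (2S,3S,4S)-3-allyl-2-[3-(TBDPSO)propyl]-3,4-dimethyl-4-(TESO)cyclohexan-1-one
Product: 16 (4S,5S,6S)-5-allyl-6-[3-(TBDPSO)propyl]-4,5-dimethyl-4-(TESO)cyclohex-1-en-1-yl triflate
Conditions: KN(SiMe3)2, THF, −78 °C; then PhNTf2, −78 → 0 °C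
Reagents that add atoms: N-phenylbis(trifluoromethanesulfonimide) (O=S(=O)(N(c1ccccc1)S(=O)(=O)C(F)(F)F)C(F)(F)F)
Why: Kinetic deprotonation takes the unhindered CH2 and not the methine next to the quaternary carbon, and O-triflation fixes the less substituted enol triflate without epimerising the α-stereocentre.

Step 13
Reactants: 17 2-bromoprop-2-en-1-ol
Product: 18 [(2-bromoprop-2-en-1-yl)oxy](tert-butyl)dimethylsilane
Conditions: TBSCl, imidazole, CH2Cl2, rt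
Reagents that add atoms: tert-butyldimethylsilyl chloride (CC(C)(C)[Si](C)(C)Cl)
Why: Silylation of the primary allylic alcohol.

Step 14
Reactants: 18 [(2-bromoprop-2-en-1-yl)oxy](tert-butyl)dimethylsilane
Product: 19 2-[3-(TBSO)prop-1-en-2-yl]-4,4,5,5-tetramethyl-1,3,2-dioxaborolane
Conditions: B2pin2, PdCl2(PPh3)2 (3 mol %), PPh3, KOPh, toluene, 50 °C
Reagents that add atoms: bis(pinacolato)diboron (CC1(C)OB(OC1(C)C)B1OC(C)(C)C(C)(C)O1)
Why: Miyaura borylation of the alkenyl bromide gives the alkenylboronate.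

Step 15
Reactants: 16 (4S,5S,6S)-5-allyl-6-[3-(TBDPSO)propyl]-4,5-dimethyl-4-(TESO)cyclohex-1-en-1-yl triflate; 19 2-[3-(TBSO)prop-1-en-2-yl]-4,4,5,5-tetramethyl-1,3,2-dioxaborolane
Product: 20 (4S,5S,6R)-5-allyl-6-[3-(TBDPSO)propyl]-1-[3-(TBSO)prop-1-en-2-yl]-4,5-dimethyl-4-(TESO)cyclohex-1-ene
Conditions: Pd(OAc)2 (5 mol %), SPhos (10 mol %), K3PO4, THF/H2O, 50 °C
Reagents that add atoms: none
Why: Suzuki–Miyaura coupling of the enol triflate with the alkenylboronate builds the 2,3-disubstituted 1,3-diene (the descriptor at the methine changes to R only through CIP priorities).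

Step 16
Reactants: 20 (4S,5S,6R)-5-allyl-6-[3-(TBDPSO)propyl]-1-[3-(TBSO)prop-1-en-2-yl]-4,5-dimethyl-4-(TESO)cyclohex-1-ene
Product: 21 (1S,2S,5Z,6R)-1-allyl-5-[1-(TBSO)propan-2-ylidene]-6-[3-(TBDPSO)propyl]-1,2-dimethyl-2-(TESO)cyclohexane
Conditions: (naphthalene)Cr(CO)3 (20 mol %), H2 (50 atm), THF, 45 °C
Reagents that add atoms: none
Why: Chromium tricarbonyl-catalysed 1,4-hydrogenation runs through the η4 s-cis diene, so the new ring CH2 and the new CH3 end cis and the CH2OTBS arm ends cis to the substituted ring carbon (Z), while the isolated allyl group is not reduced.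

Step 17
Reactants: 21 (1S,2S,5Z,6R)-1-allyl-5-[1-(TBSO)propan-2-ylidene]-6-[3-(TBDPSO)propyl]-1,2-dimethyl-2-(TESO)cyclohexane
Product: 23 2-{(1S,2S,5Z,6R)-5-[1-(TBSO)propan-2-ylidene]-6-[3-(TBDPSO)propyl]-1,2-dimethyl-2-(TESO)cyclohexyl}ethan-1-ol, via aldehyde 22 (not isolated)
Conditions: OsO4 (2 mol %), NaIO4, 2,6-lutidine, dioxane/H2O, rt; then NaBH4, MeOH, 0 °C
Reagents that add atoms: osmium tetroxide (O=[Os](=O)(=O)=O), sodium periodate ([Na+].[O-]I(=O)(=O)=O)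
Why: Lemieux–Johnson cleavage, in which OsO4 dihydroxylates the monosubstituted alkene much faster than the hindered tetrasubstituted one, followed by borohydride reduction of the aldehyde.

Step 18
Reactants: 23 2-{(1S,2S,5Z,6R)-5-[1-(TBSO)propan-2-ylidene]-6-[3-(TBDPSO)propyl]-1,2-dimethyl-2-(TESO)cyclohexyl}ethan-1-ol
Product: 24 (1S,2S,5Z,6R)-5-[1-(TBSO)propan-2-ylidene]-6-[3-(TBDPSO)propyl]-1-(2-iodoethyl)-1,2-dimethyl-2-(TESO)cyclohexane
Conditions: I2, PPh3, imidazole, CH2Cl2, 0 °C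
Reagents that add atoms: iodine (II)
Why: Appel iodination of the primary alcohol under conditions the silyl ethers tolerate.

**Side-chain fragment**

Step 19
Reactants: 25 5-bromo-2-methylpent-2-ene
Product: 26 6-methylhept-5-en-1-yne
Conditions: LiC≡CH·H2NCH2CH2NH2, DMSO, 10 °C → rt
Reagents that add atoms: lithium acetylide–ethylenediamine ([Li+].[C-]#C.NCCN)
Why: SN2 alkylation of acetylide by the primary bromide.

Step 20
Reactants: 26 6-methylhept-5-en-1-yne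
Product: 28 (E)-1-iodo-2,6-dimethylhepta-1,5-diene, via alkenylalane 27 (not isolated)
Conditions: AlMe3, Cp2ZrCl2 (25 mol %), CH2Cl2, 0 °C → rt; then I2, THF, −30 → 0 °C
Reagents that add atoms: trimethylaluminium (C[Al](C)C), iodine (II)
Why: Negishi zirconium-catalysed carboalumination adds Me and Al syn with Me on the internal carbon, and iodinolysis with retention gives the E-alkenyl iodide.

Step 21
Reactants: 29 (S)-glycidol
Product: 30 (R)-2-{[(4-methoxybenzyl)oxy]methyl}oxirane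
Conditions: NaH, PMBCl, Bu4NI (cat.), THF/DMF, 0 °C → rt
Reagents that add atoms: 4-methoxybenzyl chloride (COc1ccc(CCl)cc1)
Why: Williamson etherification that does not touch the stereocentre (S becomes R only through CIP priorities).

Step 22
Reactants: 28 (E)-1-iodo-2,6-dimethylhepta-1,5-diene; 30 (R)-2-{[(4-methoxybenzyl)oxy]methyl}oxirane
Product: 33 (2R,4E)-1-(PMBO)-5,9-dimethyldeca-4,8-dien-2-ol, via alkenyllithium 31 (not isolated), via alkenylmagnesium bromide 32 (not isolated)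
Conditions: 28, t-BuLi (2 equiv), Et2O, −78 °C; MgBr2·OEt2; then 30, CuI (10 mol %), THF, −40 → 0 °C
Reagents that add atoms: none
Why: Iodine–lithium exchange with retention of alkene geometry, transmetalation and copper-catalysed SN2 opening of the epoxide at its terminal carbon, which leaves the carbinol stereocentre as it was in 30.

Step 23
Reactants: 33 (2R,4E)-1-(PMBO)-5,9-dimethyldeca-4,8-dien-2-ol
Product: 34 (2R,4E)-2-(TBSO)-1-(PMBO)-5,9-dimethyldeca-4,8-diene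
Conditions: TBSCl, imidazole, DMF, rt
Reagents that add atoms: tert-butyldimethylsilyl chloride (CC(C)(C)[Si](C)(C)Cl)
Why: Silylation of the secondary alcohol.

Step 24
Reactants: 34 (2R,4E)-2-(TBSO)-1-(PMBO)-5,9-dimethyldeca-4,8-diene
Product: 35 (2R,4E)-2-(TBSO)-5,9-dimethyldeca-4,8-dien-1-ol
Conditions: DDQ, CH2Cl2/pH 7 buffer, 0 °C
Reagents that add atoms: none
Why: Oxidative PMB cleavage that spares silyl ethers and trisubstituted alkenes.

Step 25
Reactants: 35 (2R,4E)-2-(TBSO)-5,9-dimethyldeca-4,8-dien-1-ol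
Product: 36 (2R,4E)-2-(TBSO)-5,9-dimethyldeca-4,8-dienal
Conditions: DMP, CH2Cl2, 0 °C → rt
Reagents that add atoms: none
Why: Dess–Martin oxidation gives the α-silyloxy aldehyde without epimerisation.

Step 26
Reactants: 36 (2R,4E)-2-(TBSO)-5,9-dimethyldeca-4,8-dienal
Product: 37 (3R,5E)-3-(TBSO)-6,10-dimethylundeca-5,9-dien-1-yne
Conditions: dimethyl (1-diazo-2-oxopropyl)phosphonate, K2CO3, MeOH, 0 °C → rt
Reagents that add atoms: dimethyl (1-diazo-2-oxopropyl)phosphonate (COP(=O)(OC)C(=[N+]=[N-])C(C)=O)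
Why: Ohira–Bestmann (Seyferth–Gilbert) homologation turns the aldehyde into the terminal alkyne under mild base.

Step 27
Reactants: 37 (3R,5E)-3-(TBSO)-6,10-dimethylundeca-5,9-dien-1-yne
Product: 39 (1E,3R,5E)-1-iodo-3-(TBSO)-2,6,10-trimethylundeca-1,5,9-triene, via alkenylalane 38 (not isolated)
Conditions: AlMe3, Cp2ZrCl2 (50 mol %), ClCH2CH2Cl, rt; then I2, THF, −30 °C
Reagents that add atoms: trimethylaluminium (C[Al](C)C), iodine (II)
Why: Second Negishi carboalumination–iodination, syn and regioselective on the terminal alkyne only, gives the E-2-methylalkenyl iodide with the carbinol centre unchanged.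

**Coupling and end game**

Step 28
Reactants: 24 (1S,2S,5Z,6R)-5-[1-(TBSO)propan-2-ylidene]-6-[3-(TBDPSO)propyl]-1-(2-iodoethyl)-1,2-dimethyl-2-(TESO)cyclohexane; 39 (1E,3R,5E)-1-iodo-3-(TBSO)-2,6,10-trimethylundeca-1,5,9-triene
Product: 41 (1S,2S,5Z,6R)-1-[(3E,5R,7E)-5-(TBSO)-4,8,12-trimethyltrideca-3,7,11-trien-1-yl]-5-[1-(TBSO)propan-2-ylidene]-6-[3-(TBDPSO)propyl]-1,2-dimethyl-2-(TESO)cyclohexane, via alkylzinc iodide 40 (not isolated)
Conditions: 24, Zn dust, LiCl, THF, 40 °C; then 39, Pd(PPh3)4 (5 mol %), THF, rt → 45 °C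
Reagents that add atoms: none
Why: Negishi sp3–sp2 cross-coupling of the primary alkylzinc iodide with the alkenyl iodide, which retains the E geometry and touches no stereocentre.

Step 29
Reactants: 41 (1S,2S,5Z,6R)-1-[(3E,5R,7E)-5-(TBSO)-4,8,12-trimethyltrideca-3,7,11-trien-1-yl]-5-[1-(TBSO)propan-2-ylidene]-6-[3-(TBDPSO)propyl]-1,2-dimethyl-2-(TESO)cyclohexane
Product: 42 (2Z)-2-{(2R,3S,4S)-2-[3-(TBDPSO)propyl]-4-hydroxy-3-[(3E,5R,7E)-5-hydroxy-4,8,12-trimethyltrideca-3,7,11-trien-1-yl]-3,4-dimethylcyclohexylidene}propan-1-ol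
Conditions: HF·pyridine, pyridine, THF, 0 °C → rt
Reagents that add atoms: none
Why: Buffered HF removes both TBS ethers and the TES ether faster than the primary TBDPS ether, without the acid that could ionise the allylic alcohols.

Step 30
Reactants: 42 (2Z)-2-{(2R,3S,4S)-2-[3-(TBDPSO)propyl]-4-hydroxy-3-[(3E,5R,7E)-5-hydroxy-4,8,12-trimethyltrideca-3,7,11-trien-1-yl]-3,4-dimethylcyclohexylidene}propan-1-ol
Product: 43 (2Z)-2-{(2R,3S,4S)-2-[3-(TBDPSO)propyl]-4-hydroxy-3-[(3E,5R,7E)-5-hydroxy-4,8,12-trimethyltrideca-3,7,11-trien-1-yl]-3,4-dimethylcyclohexylidene}propanal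
Conditions: TEMPO (20 mol %), PhI(OAc)2, CH2Cl2, rt
Reagents that add atoms: none
Why: TEMPO/PhI(OAc)2 oxidation is selective for the primary allylic alcohol over the secondary and tertiary ones and keeps the Z geometry.

Step 31
Reactants: 43 (2Z)-2-{(2R,3S,4S)-2-[3-(TBDPSO)propyl]-4-hydroxy-3-[(3E,5R,7E)-5-hydroxy-4,8,12-trimethyltrideca-3,7,11-trien-1-yl]-3,4-dimethylcyclohexylidene}propanal
Product: 44 (2Z)-2-{(2R,3S,4S)-3-[(3E,5R,7E)-5-acetoxy-4,8,12-trimethyltrideca-3,7,11-trien-1-yl]-2-[3-(TBDPSO)propyl]-4-hydroxy-3,4-dimethylcyclohexylidene}propanal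
Conditions: Ac2O, pyridine, DMAP (cat.), CH2Cl2, 0 °C
Reagents that add atoms: acetic anhydride (CC(=O)OC(C)=O)
Why: Acylation takes the secondary allylic alcohol only, because the tertiary alcohol next to a quaternary carbon is too hindered and the primary alcohol is still silylated.

Step 32
Reactants: 44 (2Z)-2-{(2R,3S,4S)-3-[(3E,5R,7E)-5-acetoxy-4,8,12-trimethyltrideca-3,7,11-trien-1-yl]-2-[3-(TBDPSO)propyl]-4-hydroxy-3,4-dimethylcyclohexylidene}propanal
Product: 45 (2Z)-2-{(2R,3S,4S)-3-[(3E,5R,7E)-5-acetoxy-4,8,12-trimethyltrideca-3,7,11-trien-1-yl]-4-hydroxy-2-(3-hydroxypropyl)-3,4-dimethylcyclohexylidene}propanal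
Conditions: TBAF, AcOH, THF, rt
Reagents that add atoms: none
Why: Acetic acid-buffered fluoride cleaves the TBDPS ether without acetate migration or enal isomerisation.

**Compound list**

1 | 3-methylcyclohex-2-en-1-one | CC1=CC(=O)CCC1 | starting material
2 | (S)-3-methylcyclohex-2-en-1-ol | CC1=C[C@@H](O)CCC1 | intermediate
3 | (S)-tert-butyldimethyl[(3-methylcyclohex-2-en-1-yl)oxy]silane | CC1=C[C@@H](O[Si](C)(C)C(C)(C)C)CCC1 | intermediate
4 | (4S)-4-[(tert-butyldimethylsilyl)oxy]-2-methylcyclohex-2-en-1-ol (C1 epimers) | CC1=C[C@@H](O[Si](C)(C)C(C)(C)C)CCC1O | intermediate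
5 | (S)-4-[(tert-butyldimethylsilyl)oxy]-2-methylcyclohex-2-en-1-one | CC1=C[C@@H](O[Si](C)(C)C(C)(C)C)CCC1=O | intermediate
6 | 3-bromopropan-1-ol | OCCCBr | starting material
7 | (3-bromopropoxy)(tert-butyl)diphenylsilane | BrCCCO[Si](c1ccccc1)(c1ccccc1)C(C)(C)C | intermediate
8 | {3-[(tert-butyldiphenylsilyl)oxy]propyl}magnesium bromide | Br[Mg]CCCO[Si](c1ccccc1)(c1ccccc1)C(C)(C)C | intermediate
9 | tert-butyl{[(1S,2S)-2-{3-[(tert-butyldiphenylsilyl)oxy]propyl}-3-methyl-4-[(trimethylsilyl)oxy]cyclohex-3-en-1-yl]oxy}dimethylsilane | CC1=C(O[Si](C)(C)C)CC[C@H](O[Si](C)(C)C(C)(C)C)[C@H]1CCCO[Si](c2ccccc2)(c2ccccc2)C(C)(C)C | intermediate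
10 | lithium (3S,4S)-4-[(tert-butyldimethylsilyl)oxy]-3-{3-[(tert-butyldiphenylsilyl)oxy]propyl}-2-methylcyclohex-1-en-1-olate | CC1=C(O[Li])CC[C@H](O[Si](C)(C)C(C)(C)C)[C@H]1CCCO[Si](c2ccccc2)(c2ccccc2)C(C)(C)C | intermediate
11 | (2S,3S,4S)-2-allyl-4-[(tert-butyldimethylsilyl)oxy]-3-{3-[(tert-butyldiphenylsilyl)oxy]propyl}-2-methylcyclohexan-1-one | C=CC[C@@]1(C)[C@H](CCCO[Si](c2ccccc2)(c2ccccc2)C(C)(C)C)[C@@H](O[Si](C)(C)C(C)(C)C)CCC1=O | intermediate
12 | (1S,2S,3S,4S)-2-allyl-4-[(tert-butyldimethylsilyl)oxy]-3-{3-[(tert-butyldiphenylsilyl)oxy]propyl}-1,2-dimethylcyclohexan-1-ol | C=CC[C@@]1(C)[C@H](CCCO[Si](c2ccccc2)(c2ccccc2)C(C)(C)C)[C@@H](O[Si](C)(C)C(C)(C)C)CC[C@]1(C)O | intermediate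
13 | (1S,2S,3S,4S)-2-allyl-3-{3-[(tert-butyldiphenylsilyl)oxy]propyl}-1,2-dimethylcyclohexane-1,4-diol | C=CC[C@@]1(C)[C@H](CCCO[Si](c2ccccc2)(c2ccccc2)C(C)(C)C)[C@@H](O)CC[C@]1(C)O | intermediate
14 | (2S,3S,4S)-3-allyl-2-{3-[(tert-butyldiphenylsilyl)oxy]propyl}-4-hydroxy-3,4-dimethylcyclohexan-1-one | C=CC[C@@]1(C)[C@H](CCCO[Si](c2ccccc2)(c2ccccc2)C(C)(C)C)C(=O)CC[C@]1(C)O | intermediate
15 | (2S,3S,4S)-3-allyl-2-{3-[(tert-butyldiphenylsilyl)oxy]propyl}-3,4-dimethyl-4-[(triethylsilyl)oxy]cyclohexan-1-one | C=CC[C@@]1(C)[C@H](CCCO[Si](c2ccccc2)(c2ccccc2)C(C)(C)C)C(=O)CC[C@]1(C)O[Si](CC)(CC)CC | intermediate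
16 | (4S,5S,6S)-5-allyl-6-{3-[(tert-butyldiphenylsilyl)oxy]propyl}-4,5-dimethyl-4-[(triethylsilyl)oxy]cyclohex-1-en-1-yl trifluoromethanesulfonate | C=CC[C@@]1(C)[C@H](CCCO[Si](c2ccccc2)(c2ccccc2)C(C)(C)C)C(OS(=O)(=O)C(F)(F)F)=CC[C@]1(C)O[Si](CC)(CC)CC | intermediate
17 | 2-bromoprop-2-en-1-ol | OCC(Br)=C | starting material
18 | [(2-bromoprop-2-en-1-yl)oxy](tert-butyl)dimethylsilane | C=C(Br)CO[Si](C)(C)C(C)(C)C | intermediate
19 | tert-butyldimethyl{[2-(4,4,5,5-tetramethyl-1,3,2-dioxaborolan-2-yl)prop-2-en-1-yl]oxy}silane | C=C(CO[Si](C)(C)C(C)(C)C)B1OC(C)(C)C(C)(C)O1 | intermediate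
20 | tert-butyl({2-[(4S,5S,6R)-5-allyl-6-{3-[(tert-butyldiphenylsilyl)oxy]propyl}-4,5-dimethyl-4-[(triethylsilyl)oxy]cyclohex-1-en-1-yl]prop-2-en-1-yl}oxy)dimethylsilane | C=CC[C@@]1(C)[C@H](CCCO[Si](c2ccccc2)(c2ccccc2)C(C)(C)C)C(C(=C)CO[Si](C)(C)C(C)(C)C)=CC[C@]1(C)O[Si](CC)(CC)CC | intermediate
21 | (1S,2S,5Z,6R)-1-allyl-5-{1-[(tert-butyldimethylsilyl)oxy]propan-2-ylidene}-6-{3-[(tert-butyldiphenylsilyl)oxy]propyl}-1,2-dimethyl-2-[(triethylsilyl)oxy]cyclohexane | C=CC[C@@]1(C)[C@H](CCCO[Si](c2ccccc2)(c2ccccc2)C(C)(C)C)/C(=C(/C)CO[Si](C)(C)C(C)(C)C)CC[C@]1(C)O[Si](CC)(CC)CC | intermediate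
22 | 2-[(1S,2S,5Z,6R)-5-{1-[(tert-butyldimethylsilyl)oxy]propan-2-ylidene}-6-{3-[(tert-butyldiphenylsilyl)oxy]propyl}-1,2-dimethyl-2-[(triethylsilyl)oxy]cyclohexyl]acetaldehyde | O=CC[C@@]1(C)[C@H](CCCO[Si](c2ccccc2)(c2ccccc2)C(C)(C)C)/C(=C(/C)CO[Si](C)(C)C(C)(C)C)CC[C@]1(C)O[Si](CC)(CC)CC | intermediate
23 | 2-[(1S,2S,5Z,6R)-5-{1-[(tert-butyldimethylsilyl)oxy]propan-2-ylidene}-6-{3-[(tert-butyldiphenylsilyl)oxy]propyl}-1,2-dimethyl-2-[(triethylsilyl)oxy]cyclohexyl]ethan-1-ol | OCC[C@@]1(C)[C@H](CCCO[Si](c2ccccc2)(c2ccccc2)C(C)(C)C)/C(=C(/C)CO[Si](C)(C)C(C)(C)C)CC[C@]1(C)O[Si](CC)(CC)CC | intermediate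
24 | (1S,2S,5Z,6R)-5-{1-[(tert-butyldimethylsilyl)oxy]propan-2-ylidene}-6-{3-[(tert-butyldiphenylsilyl)oxy]propyl}-1-(2-iodoethyl)-1,2-dimethyl-2-[(triethylsilyl)oxy]cyclohexane | ICC[C@@]1(C)[C@H](CCCO[Si](c2ccccc2)(c2ccccc2)C(C)(C)C)/C(=C(/C)CO[Si](C)(C)C(C)(C)C)CC[C@]1(C)O[Si](CC)(CC)CC | intermediate
25 | 5-bromo-2-methylpent-2-ene | CC(C)=CCCBr | starting material
26 | 6-methylhept-5-en-1-yne | CC(C)=CCCC#C | intermediate
27 | [(E)-2,6-dimethylhepta-1,5-dien-1-yl]dimethylalane | CC(C)=CCC/C(C)=C/[Al](C)C | intermediate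
28 | (E)-1-iodo-2,6-dimethylhepta-1,5-diene | CC(C)=CCC/C(C)=C/I | intermediate
29 | (S)-glycidol [(S)-oxiran-2-ylmethanol] | OC[C@H]1CO1 | starting material
30 | (R)-2-{[(4-methoxybenzyl)oxy]methyl}oxirane | COc1ccc(COC[C@H]2CO2)cc1 | intermediate
31 | [(E)-2,6-dimethylhepta-1,5-dien-1-yl]lithium | CC(C)=CCC/C(C)=C/[Li] | intermediate
32 | [(E)-2,6-dimethylhepta-1,5-dien-1-yl]magnesium bromide | CC(C)=CCC/C(C)=C/[Mg]Br | intermediate
33 | (2R,4E)-1-[(4-methoxybenzyl)oxy]-5,9-dimethyldeca-4,8-dien-2-ol | COc1ccc(COC[C@H](O)C/C=C(\C)CCC=C(C)C)cc1 | intermediate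
34 | tert-butyl{[(2R,4E)-1-[(4-methoxybenzyl)oxy]-5,9-dimethyldeca-4,8-dien-2-yl]oxy}dimethylsilane | COc1ccc(COC[C@H](O[Si](C)(C)C(C)(C)C)C/C=C(\C)CCC=C(C)C)cc1 | intermediate
35 | (2R,4E)-2-[(tert-butyldimethylsilyl)oxy]-5,9-dimethyldeca-4,8-dien-1-ol | OC[C@H](O[Si](C)(C)C(C)(C)C)C/C=C(\C)CCC=C(C)C | intermediate
36 | (2R,4E)-2-[(tert-butyldimethylsilyl)oxy]-5,9-dimethyldeca-4,8-dienal | O=C[C@H](O[Si](C)(C)C(C)(C)C)C/C=C(\C)CCC=C(C)C | intermediate
37 | tert-butyl{[(3R,5E)-6,10-dimethylundeca-5,9-dien-1-yn-3-yl]oxy}dimethylsilane | C#C[C@H](O[Si](C)(C)C(C)(C)C)C/C=C(\C)CCC=C(C)C | intermediate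
38 | {(1E,3R,5E)-3-[(tert-butyldimethylsilyl)oxy]-2,6,10-trimethylundeca-1,5,9-trien-1-yl}dimethylalane | CC(C)(C)[Si](C)(C)O[C@H](C/C=C(\C)CCC=C(C)C)/C(C)=C/[Al](C)C | intermediate
39 | tert-butyl{[(1E,3R,5E)-1-iodo-2,6,10-trimethylundeca-1,5,9-trien-3-yl]oxy}dimethylsilane | CC(C)(C)[Si](C)(C)O[C@H](C/C=C(\C)CCC=C(C)C)/C(C)=C/I | intermediate
40 | {2-[(1S,2S,5Z,6R)-5-{1-[(tert-butyldimethylsilyl)oxy]propan-2-ylidene}-6-{3-[(tert-butyldiphenylsilyl)oxy]propyl}-1,2-dimethyl-2-[(triethylsilyl)oxy]cyclohexyl]ethyl}zinc iodide | I[Zn]CC[C@@]1(C)[C@H](CCCO[Si](c2ccccc2)(c2ccccc2)C(C)(C)C)/C(=C(/C)CO[Si](C)(C)C(C)(C)C)CC[C@]1(C)O[Si](CC)(CC)CC | intermediate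
41 | (1S,2S,5Z,6R)-1-{(3E,5R,7E)-5-[(tert-butyldimethylsilyl)oxy]-4,8,12-trimethyltrideca-3,7,11-trien-1-yl}-5-{1-[(tert-butyldimethylsilyl)oxy]propan-2-ylidene}-6-{3-[(tert-butyldiphenylsilyl)oxy]propyl}-1,2-dimethyl-2-[(triethylsilyl)oxy]cyclohexane | CC(C)(C)[Si](C)(C)O[C@H](C/C=C(\C)CCC=C(C)C)/C(C)=C/CC[C@@]1(C)[C@H](CCCO[Si](c2ccccc2)(c2ccccc2)C(C)(C)C)/C(=C(/C)CO[Si](C)(C)C(C)(C)C)CC[C@]1(C)O[Si](CC)(CC)CC | intermediate
42 | (2Z)-2-[(2R,3S,4S)-2-{3-[(tert-butyldiphenylsilyl)oxy]propyl}-4-hydroxy-3-[(3E,5R,7E)-5-hydroxy-4,8,12-trimethyltrideca-3,7,11-trien-1-yl]-3,4-dimethylcyclohexylidene]propan-1-ol | O[C@H](C/C=C(\C)CCC=C(C)C)/C(C)=C/CC[C@@]1(C)[C@H](CCCO[Si](c2ccccc2)(c2ccccc2)C(C)(C)C)/C(=C(/C)CO)CC[C@]1(C)O | intermediate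
43 | (2Z)-2-[(2R,3S,4S)-2-{3-[(tert-butyldiphenylsilyl)oxy]propyl}-4-hydroxy-3-[(3E,5R,7E)-5-hydroxy-4,8,12-trimethyltrideca-3,7,11-trien-1-yl]-3,4-dimethylcyclohexylidene]propanal | O[C@H](C/C=C(\C)CCC=C(C)C)/C(C)=C/CC[C@@]1(C)[C@H](CCCO[Si](c2ccccc2)(c2ccccc2)C(C)(C)C)/C(=C(/C)C=O)CC[C@]1(C)O | intermediate
44 | (2Z)-2-[(2R,3S,4S)-3-[(3E,5R,7E)-5-acetoxy-4,8,12-trimethyltrideca-3,7,11-trien-1-yl]-2-{3-[(tert-butyldiphenylsilyl)oxy]propyl}-4-hydroxy-3,4-dimethylcyclohexylidene]propanal | CC(=O)O[C@H](C/C=C(\C)CCC=C(C)C)/C(C)=C/CC[C@@]1(C)[C@H](CCCO[Si](c2ccccc2)(c2ccccc2)C(C)(C)C)/C(=C(/C)C=O)CC[C@]1(C)O | intermediate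
45 | (2Z)-2-[(2R,3S,4S)-3-[(3E,5R,7E)-5-acetoxy-4,8,12-trimethyltrideca-3,7,11-trien-1-yl]-4-hydroxy-2-(3-hydroxypropyl)-3,4-dimethylcyclohexylidene]propanal (CNP0421354.1) | CC(=O)O[C@H](C/C=C(\C)CCC=C(C)C)/C(C)=C/CC[C@@]1(C)[C@H](CCCO)/C(=C(/C)C=O)CC[C@]1(C)O | target

**Totals**

Total step count: 32. Longest linear sequence: 20 steps (1–4, 6–12, 15–18, 28–32).

**Three steps most likely to fail, with fallbacks**

Step 3 (SeO2 allylic oxidation). The ring CH2, the methyl group and the silyloxy-bearing CH all compete, and yields of such oxidations are often modest. The fallback sets out from 1 and comes back at 5. Enone 1 is oxidised at its γ-methylene with Pd(OH)2/C and t-BuOOH (K2CO3, CH2Cl2) to 2-methylcyclohex-2-ene-1,4-dione F1. CBS reduction with the (R)-oxazaborolidine and catecholborane at −78 °C then takes the less hindered carbonyl, the one flanked by CH= and not by C(Me)=, and gives (S)-4-hydroxy-2-methylcyclohex-2-en-1-one F2. Silylation with TBSCl and imidazole gives 5. The regioselectivity of the reduction is the open point of this fallback.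

Step 16 (1,4-hydrogenation). The diene is 2,3-disubstituted and flanked by a quaternary centre, so binding to Cr(CO)3 may be slow. The fallback sets out from 15 and comes back at 21. Ketone 15 is treated with CH2=C(CH3)MgBr and CeCl3 to give the tertiary allylic alcohol (2S,3S,4S)-3-allyl-2-[3-(TBDPSO)propyl]-3,4-dimethyl-1-(prop-1-en-2-yl)-4-(TESO)cyclohexan-1-ol F3. Babler–Dauben oxidative 1,3-transposition with pyridinium chlorochromate, C5H5NH[CrO3Cl], gives the enal (2Z)-2-{(2R,3S,4S)-3-allyl-2-[3-(TBDPSO)propyl]-3,4-dimethyl-4-(TESO)cyclohexylidene}propanal F4. This enal would form as a Z/E mixture, so the Z isomer has to be separated and the E isomer recycled by iodine-catalysed equilibration; this fallback is therefore not stereospecific. Luche reduction (NaBH4, CeCl3·7H2O, MeOH) gives (2Z)-2-{(2R,3S,4S)-3-allyl-2-[3-(TBDPSO)propyl]-3,4-dimethyl-4-(TESO)cyclohexylidene}propan-1-ol F5, and TBSCl with imidazole gives 21.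

Step 28 (fragment coupling). Zinc insertion into a hindered, polyfunctional iodide and the following Pd step risk protodemetalation and β-hydride loss on the most valuable material. The fallback sets out from 39 and 24 and comes back at 41, with the polarity reversed and no palladium. Alkenyl iodide 39 is lithiated (t-BuLi, Et2O, −78 °C) to {(1E,3R,5E)-3-[(tert-butyldimethylsilyl)oxy]-2,6,10-trimethylundeca-1,5,9-trien-1-yl}lithium F6. Its geometry is retained, and the silyloxy group sits trans to lithium, so no silyl migration is possible. F6 is then alkylated by primary iodide 24 in THF/HMPA (−78 → 0 °C) in an SN2 reaction that forms the same C–C bond and gives 41.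

**Further compounds**

F1 | step 3 | 2-methylcyclohex-2-ene-1,4-dione | CC1=CC(=O)CCC1=O
F2 | step 3 | (S)-4-hydroxy-2-methylcyclohex-2-en-1-one | CC1=C[C@@H](O)CCC1=O
F3 | step 16 | (2S,3S,4S)-3-allyl-2-{3-[(tert-butyldiphenylsilyl)oxy]propyl}-3,4-dimethyl-1-(prop-1-en-2-yl)-4-[(triethylsilyl)oxy]cyclohexan-1-ol (C1 epimers) | C=CC[C@@]1(C)[C@H](CCCO[Si](c2ccccc2)(c2ccccc2)C(C)(C)C)C(O)(C(C)=C)CC[C@]1(C)O[Si](CC)(CC)CC
F4 | step 16 | (2Z)-2-[(2R,3S,4S)-3-allyl-2-{3-[(tert-butyldiphenylsilyl)oxy]propyl}-3,4-dimethyl-4-[(triethylsilyl)oxy]cyclohexylidene]propanal | C=CC[C@@]1(C)[C@H](CCCO[Si](c2ccccc2)(c2ccccc2)C(C)(C)C)/C(=C(/C)C=O)CC[C@]1(C)O[Si](CC)(CC)CC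
F5 | step 16 | (2Z)-2-[(2R,3S,4S)-3-allyl-2-{3-[(tert-butyldiphenylsilyl)oxy]propyl}-3,4-dimethyl-4-[(triethylsilyl)oxy]cyclohexylidene]propan-1-ol | C=CC[C@@]1(C)[C@H](CCCO[Si](c2ccccc2)(c2ccccc2)C(C)(C)C)/C(=C(/C)CO)CC[C@]1(C)O[Si](CC)(CC)CC
F6 | step 28 | {(1E,3R,5E)-3-[(tert-butyldimethylsilyl)oxy]-2,6,10-trimethylundeca-1,5,9-trien-1-yl}lithium | CC(C)(C)[Si](C)(C)O[C@H](C/C=C(\C)CCC=C(C)C)/C(C)=C/[Li]
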